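**Plan**
- Retrosynthesis first removes the two benzyl ethers (O5, O5') and the C3–OMe group (C3–O traced back to C3–H), leaving a 3-unsubstituted flavone.
- Ring C is then cut at C4a–C4, C4–C3 and O1–C2. The C4 carbonyl lies between A-ring carbon C4a and C3, and O1 sits on the neighbouring C8a, so C4 can be carbon monoxide placed between an ortho-iodophenol and the B-ring arylacetylene.
- Forward, the A-ring iodophenol comes from 3-bromo-4,5-dimethoxybenzaldehyde (Baeyer–Villiger, benzylation, Br→OH, acetal-directed ortho-iodination). The B-ring alkyne comes from 4-(benzyloxy)phenol (iodination, methylation, Sonogashira, desilylation).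
- Rings A and B are bought. The pyranone ring C is the only ring closed, in the three-component carbonylative annulation. C3 hydroxylation, O-methylation and double hydrogenolysis finish the route.
- Stereochemistry: none to set, because the target is a planar, achiral flavone.

Key step: step 11

Remark: the target SMILES has no stereocentre, stereogenic axis or stereogenic double bond, so it is treated as one achiral compound and no enantiomer question arises.
Remark: 3-bromo-4,5-dimethoxybenzaldehyde is taken as a catalogue compound (otherwise one O-methylation from 5-bromovanillin).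

**Route**

Step 1
Reactants: 1 3-bromo-4,5-dimethoxybenzaldehyde
Product: 3 3-bromo-4,5-dimethoxyphenol, via aryl formate 2 (not isolated)
Conditions: mCPBA, CH2Cl2, 0 °C → rt; aq NaHCO3 wash; then K2CO3 (cat.), MeOH, rt
Reagents that add atoms: 3-chloroperoxybenzoic acid, O=C(OO)c1cccc(Cl)c1
Why: Baeyer–Villiger (Dakin-type) oxidation, in which the electron-rich aryl group migrates in the Criegee adduct of the aldehyde and the resulting aryl formate is methanolysed to the phenol.

Step 2
Reactants: 3 3-bromo-4,5-dimethoxyphenol
Product: 4 5-(benzyloxy)-1-bromo-2,3-dimethoxybenzene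
Conditions: BnBr, K2CO3, DMF, rt
Reagents that add atoms: benzyl bromide, BrCc1ccccc1
Why: Williamson etherification of an unhindered phenoxide with a reactive benzylic halide should be clean and masks the future 5-OH until the last step.

Step 3
Reactants: 4 5-(benzyloxy)-1-bromo-2,3-dimethoxybenzene
Product: 7 5-(benzyloxy)-2,3-dimethoxyphenol, via aryllithium 5 (not isolated), via lithium aryltrimethoxyborate 6 (not isolated)
Conditions: n-BuLi, THF, −78 °C; B(OMe)3, −78 °C → rt; AcOH, 30% H2O2, 0 °C → rt
Reagents that add atoms: hydrogen peroxide, OO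
Why: Bromine–lithium exchange at −78 °C is faster than any deprotonation, and borate trapping followed by oxidative 1,2-aryl migration (boronate oxidation) should replace Br by OH at the same carbon.

Step 4
Reactants: 7 5-(benzyloxy)-2,3-dimethoxyphenol
Product: 8 5-(benzyloxy)-1,2-dimethoxy-3-(methoxymethoxy)benzene
Conditions: MOMCl, i-Pr2NEt, CH2Cl2, 0 °C → rt
Reagents that add atoms: chloromethyl methyl ether, COCCl
Why: O-alkylation to the methoxymethyl ether installs a chelating directing group for metalation that can later be removed by acid without touching the benzyl ether.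

Step 5
Reactants: 8 5-(benzyloxy)-1,2-dimethoxy-3-(methoxymethoxy)benzene
Product: 10 1-(benzyloxy)-2-iodo-4,5-dimethoxy-3-(methoxymethoxy)benzene, via aryllithium 9 (not isolated)
Conditions: n-BuLi, THF, −20 → 0 °C; I2, −78 °C → rt
Reagents that add atoms: iodine, II
Why: Directed ortho-metalation should occur at the CH between OMOM and OBn, where two oxygens acidify the position and the distal acetal oxygen can hold lithium, whereas the other ring CH sits beside a methoxy group whose methyl is pushed toward it by the neighbouring OMe; iodinolysis of the aryllithium then gives the iodide.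

Step 6
Reactants: 10 1-(benzyloxy)-2-iodo-4,5-dimethoxy-3-(methoxymethoxy)benzene
Product: 11 3-(benzyloxy)-2-iodo-5,6-dimethoxyphenol
Conditions: HCl (cat.), MeOH/THF, rt
Reagents that add atoms: none
Why: Acid-catalysed acetal cleavage (transacetalisation to methanol) should free only the MOM-protected phenol, since benzyl and methyl aryl ethers are inert to dilute acid at room temperature.

Step 7
Reactants: 12 4-(benzyloxy)phenol
Product: 13 4-(benzyloxy)-2-iodophenol
Conditions: NIS (1.0 equiv), p-TsOH (10 mol %), MeCN, rt
Reagents that add atoms: N-iodosuccinimide, O=C1CCC(=O)N1I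
Why: Electrophilic aromatic iodination should go ortho to the free hydroxyl, the stronger activating group, because the para position is blocked.

Step 8
Reactants: 13 4-(benzyloxy)-2-iodophenol
Product: 14 4-(benzyloxy)-2-iodo-1-methoxybenzene
Conditions: MeI, K2CO3, acetone, reflux
Reagents that add atoms: iodomethane, CI
Why: Williamson methylation of the only free phenol fixes the future 2'-methoxy group.

Step 9
Reactants: 14 4-(benzyloxy)-2-iodo-1-methoxybenzene; 15 ethynyltrimethylsilane
Product: 16 {[5-(benzyloxy)-2-methoxyphenyl]ethynyl}trimethylsilane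
Conditions: PdCl2(PPh3)2 (2 mol %), CuI (4 mol %), Et3N/THF, rt
Reagents that add atoms: none
Why: Sonogashira coupling of an aryl iodide with a silyl-capped acetylene should proceed at room temperature, the silyl group preventing double arylation.

Step 10
Reactants: 16 {[5-(benzyloxy)-2-methoxyphenyl]ethynyl}trimethylsilane
Product: 17 4-(benzyloxy)-2-ethynyl-1-methoxybenzene
Conditions: K2CO3 (cat.), MeOH/CH2Cl2, rt
Reagents that add atoms: none
Why: Base-catalysed protodesilylation (methanolysis of the C(sp)–Si bond) should release the terminal alkyne without affecting the ethers.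

Step 11
Reactants: 11 3-(benzyloxy)-2-iodo-5,6-dimethoxyphenol; 17 4-(benzyloxy)-2-ethynyl-1-methoxybenzene; 18 carbon monoxide
Product: 21 5-(benzyloxy)-2-[5-(benzyloxy)-2-methoxyphenyl]-7,8-dimethoxy-4H-chromen-4-one, via hydroxyaryl ynone 19 (not isolated), via diethylamino enone 20 (not isolated)
Conditions: PdCl2(dppf) (5 mol %), Et2NH, CO (20 bar), 120 °C, autoclave
Reagents that add atoms: none
Why: Pd(0) formed in situ should add oxidatively to the C–I bond of 11, CO should insert to give an aroyl–Pd(II) species, and coupling with the amine-deprotonated alkyne 17 followed by reductive elimination should give ynone 19, forming C4a–C4 and C4–C3 (copper-free carbonylative Sonogashira coupling). Diethylamine should then add to the ynone to give β-amino enone 20, and the ortho hydroxyl should displace the amine by addition–elimination at the amine-bearing carbon, forming O1–C2; with respect to the ynone this is a 6-endo-dig oxa-Michael closure of the pyranone ring. The closest known reaction is the Pd-catalysed carbonylative annulation of ortho-iodophenols with terminal arylacetylenes to flavones. No stereocentre is formed. The step needs carbonylative coupling to beat direct coupling to a 2-arylbenzofuran, which CO pressure and the absence of copper favour, and six-membered closure to beat five-membered aurone closure, which the enaminone secures because only its amine-bearing carbon remains electrophilic. The A-ring regiochemistry is fixed by the substrate, since only one of the two oxygens flanking the iodide is a free hydroxyl and the other is benzylated.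

Step 12
Reactants: 21 5-(benzyloxy)-2-[5-(benzyloxy)-2-methoxyphenyl]-7,8-dimethoxy-4H-chromen-4-one
Product: 24 5-(benzyloxy)-2-[5-(benzyloxy)-2-methoxyphenyl]-3-hydroxy-7,8-dimethoxy-4H-chromen-4-one, via 3-lithioflavone 22 (not isolated), via lithium flavonyltrimethoxyborate 23 (not isolated)
Conditions: LDA, THF, −78 °C; B(OMe)3, −78 °C → rt; AcOH, 30% H2O2, rt
Reagents that add atoms: hydrogen peroxide, OO
Why: Directed lithiation at C3, the only vinylic CH, which is acidified by the C4 carbonyl and held by lithium chelation to the carbonyl oxygen, followed by borate trapping and boronate oxidation, should deliver the flavonol as known for 5-alkoxyflavones.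

Step 13
Reactants: 24 5-(benzyloxy)-2-[5-(benzyloxy)-2-methoxyphenyl]-3-hydroxy-7,8-dimethoxy-4H-chromen-4-one
Product: 25 5-(benzyloxy)-2-[5-(benzyloxy)-2-methoxyphenyl]-3,7,8-trimethoxy-4H-chromen-4-one
Conditions: MeI, K2CO3, acetone, reflux
Reagents that add atoms: iodomethane, CI
Why: Williamson methylation of the acidic 3-hydroxyl, the only free OH in the molecule, should give the 3-methyl ether.

Step 14
Reactants: 25 5-(benzyloxy)-2-[5-(benzyloxy)-2-methoxyphenyl]-3,7,8-trimethoxy-4H-chromen-4-one
Product: 26 5,5'-dihydroxy-3,7,8,2'-tetramethoxyflavone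
Conditions: H2 (1 atm), 10% Pd/C, EtOAc/MeOH, rt
Reagents that add atoms: none
Why: Catalytic hydrogenolysis should cleave both benzyl aryl ethers while the methyl ethers and the tetrasubstituted pyranone double bond remain untouched under these mild conditions.

**Compound list**

1 | 3-bromo-4,5-dimethoxybenzaldehyde | O=Cc1cc(Br)c(OC)c(OC)c1 | starting material
2 | 3-bromo-4,5-dimethoxyphenyl formate (not isolated) | O=COc1cc(Br)c(OC)c(OC)c1 | intermediate
3 | 3-bromo-4,5-dimethoxyphenol | Oc1cc(Br)c(OC)c(OC)c1 | intermediate
4 | 5-(benzyloxy)-1-bromo-2,3-dimethoxybenzene | COc1cc(OCc2ccccc2)cc(Br)c1OC | intermediate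
5 | [5-(benzyloxy)-2,3-dimethoxyphenyl]lithium (not isolated) | [Li]c1cc(OCc2ccccc2)cc(OC)c1OC | intermediate
6 | lithium [5-(benzyloxy)-2,3-dimethoxyphenyl]trimethoxyborate (not isolated) | [Li+].CO[B-](OC)(OC)c1cc(OCc2ccccc2)cc(OC)c1OC | intermediate
7 | 5-(benzyloxy)-2,3-dimethoxyphenol | COc1cc(OCc2ccccc2)cc(O)c1OC | intermediate
8 | 5-(benzyloxy)-1,2-dimethoxy-3-(methoxymethoxy)benzene | COCOc1cc(OCc2ccccc2)cc(OC)c1OC | intermediate
9 | [6-(benzyloxy)-3,4-dimethoxy-2-(methoxymethoxy)phenyl]lithium (not isolated) | [Li]c1c(OCOC)c(OC)c(OC)cc1OCc1ccccc1 | intermediate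
10 | 1-(benzyloxy)-2-iodo-4,5-dimethoxy-3-(methoxymethoxy)benzene | COCOc1c(I)c(OCc2ccccc2)cc(OC)c1OC | intermediate
11 | 3-(benzyloxy)-2-iodo-5,6-dimethoxyphenol | COc1cc(OCc2ccccc2)c(I)c(O)c1OC | intermediate
12 | 4-(benzyloxy)phenol | Oc1ccc(OCc2ccccc2)cc1 | starting material
13 | 4-(benzyloxy)-2-iodophenol | Oc1ccc(OCc2ccccc2)cc1I | intermediate
14 | 4-(benzyloxy)-2-iodo-1-methoxybenzene | COc1ccc(OCc2ccccc2)cc1I | intermediate
15 | ethynyltrimethylsilane | C#C[Si](C)(C)C | starting material
16 | {[5-(benzyloxy)-2-methoxyphenyl]ethynyl}trimethylsilane | COc1ccc(OCc2ccccc2)cc1C#C[Si](C)(C)C | intermediate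
17 | 4-(benzyloxy)-2-ethynyl-1-methoxybenzene | COc1ccc(OCc2ccccc2)cc1C#C | intermediate
18 | carbon monoxide | [C-]#[O+] | starting material
19 | 1-[6-(benzyloxy)-2-hydroxy-3,4-dimethoxyphenyl]-3-[5-(benzyloxy)-2-methoxyphenyl]prop-2-yn-1-one (not isolated) | COc1ccc(OCc2ccccc2)cc1C#CC(=O)c1c(O)c(OC)c(OC)cc1OCc1ccccc1 | intermediate
20 | (E)-1-[6-(benzyloxy)-2-hydroxy-3,4-dimethoxyphenyl]-3-[5-(benzyloxy)-2-methoxyphenyl]-3-(diethylamino)prop-2-en-1-one (not isolated; E isomer expected, geometry of no consequence for the closure) | CCN(CC)/C(=C/C(=O)c1c(O)c(OC)c(OC)cc1OCc1ccccc1)c1cc(OCc2ccccc2)ccc1OC | intermediate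
21 | 5-(benzyloxy)-2-[5-(benzyloxy)-2-methoxyphenyl]-7,8-dimethoxy-4H-chromen-4-one | COc1ccc(OCc2ccccc2)cc1-c1cc(=O)c2c(OCc3ccccc3)cc(OC)c(OC)c2o1 | intermediate
22 | {5-(benzyloxy)-2-[5-(benzyloxy)-2-methoxyphenyl]-7,8-dimethoxy-4-oxo-4H-chromen-3-yl}lithium (not isolated) | [Li]c1c(-c2cc(OCc3ccccc3)ccc2OC)oc2c(OC)c(OC)cc(OCc3ccccc3)c2c1=O | intermediate
23 | lithium {5-(benzyloxy)-2-[5-(benzyloxy)-2-methoxyphenyl]-7,8-dimethoxy-4-oxo-4H-chromen-3-yl}trimethoxyborate (not isolated) | [Li+].CO[B-](OC)(OC)c1c(-c2cc(OCc3ccccc3)ccc2OC)oc2c(OC)c(OC)cc(OCc3ccccc3)c2c1=O | intermediate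
24 | 5-(benzyloxy)-2-[5-(benzyloxy)-2-methoxyphenyl]-3-hydroxy-7,8-dimethoxy-4H-chromen-4-one | COc1ccc(OCc2ccccc2)cc1-c1oc2c(OC)c(OC)cc(OCc3ccccc3)c2c(=O)c1O | intermediate
25 | 5-(benzyloxy)-2-[5-(benzyloxy)-2-methoxyphenyl]-3,7,8-trimethoxy-4H-chromen-4-one | COc1ccc(OCc2ccccc2)cc1-c1oc2c(OC)c(OC)cc(OCc3ccccc3)c2c(=O)c1OC | intermediate
26 | 5,5'-dihydroxy-3,7,8,2'-tetramethoxyflavone [5-hydroxy-2-(5-hydroxy-2-methoxyphenyl)-3,7,8-trimethoxy-4H-chromen-4-one] | COc1ccc(O)cc1-c1oc2c(OC)c(OC)cc(O)c2c(=O)c1OC | target

**Totals**

Total step count: 14.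
Longest linear sequence: 10 steps (steps 1–6, then 11–14); the alkyne branch (steps 7–10) joins at step 11.

**Steps most likely to fail**

1. Step 11. Oxidative addition into the electron-rich, doubly ortho-substituted C–I bond may be slow, more so once the phenol is deprotonated by the amine. That would let CO-free coupling with cyclisation to a 2-arylbenzofuran, or alkyne oligomerisation, outrun the carbonylative path.
Fallback: the three bond formations would be separated and run without a free phenol. It sets out from MOM ether 10 (already in the route), alkyne 17 and CO 18. A carbonylative Sonogashira coupling (PdCl2(PPh3)2, Et3N, CO 1–5 bar, THF, rt → 50 °C) should give the protected ynone 1-[6-(benzyloxy)-3,4-dimethoxy-2-(methoxymethoxy)phenyl]-3-[5-(benzyloxy)-2-methoxyphenyl]prop-2-yn-1-one F1. Dilute HCl in MeOH would remove the acetal to give hydroxy ynone 19. Diethylamine in EtOH would then close 19 through enaminone 20, and the sequence comes back to the route at flavone 21.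

2. Step 5. Butyllithium may deprotonate the benzylic CH2 of the benzyl ether (followed by Wittig rearrangement), or metalate the ring CH between OMe and OBn, so that iodine ends up at the wrong position or the ether is lost.
Fallback: the acetal director and the 0 °C metalation would be replaced by a carbamate director that is metalated at −78 °C and unmasked by base. It sets out from phenol 7. Carbamoylation (Et2NCOCl, K2CO3, MeCN, reflux) should give 5-(benzyloxy)-2,3-dimethoxyphenyl N,N-diethylcarbamate F2. Metalation with s-BuLi/TMEDA in THF at −78 °C and an I2 quench should give 3-(benzyloxy)-2-iodo-5,6-dimethoxyphenyl N,N-diethylcarbamate F3. Cleavage of the carbamate with KOH in aqueous EtOH at reflux comes back to the route at iodophenol 11.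

3. Step 12. The 3-lithiochromone may open by β-elimination of the phenoxide (reverting to an ynone), or metalation may be incomplete next to the ortho-substituted B ring, so that little boronate is formed.
Fallback: the C3 oxygen would be brought in by electrophilic oxidation instead of metalation. It sets out from flavone 21. Dimethyldioxirane in acetone/CH2Cl2 at 0 °C should give the 2,3-epoxide rac-5-(benzyloxy)-2-[5-(benzyloxy)-2-methoxyphenyl]-2,3-epoxy-7,8-dimethoxy-2,3-dihydro-4H-chromen-4-one F4. Catalytic p-TsOH in CH2Cl2 should open the epoxide and tautomerise it, which comes back to the route at flavonol 24.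

**Further compounds**

F1 | step 11 | 1-[6-(benzyloxy)-3,4-dimethoxy-2-(methoxymethoxy)phenyl]-3-[5-(benzyloxy)-2-methoxyphenyl]prop-2-yn-1-one | COCOc1c(C(=O)C#Cc2cc(OCc3ccccc3)ccc2OC)c(OCc2ccccc2)cc(OC)c1OC
F2 | step 5 | 5-(benzyloxy)-2,3-dimethoxyphenyl N,N-diethylcarbamate | CCN(CC)C(=O)Oc1cc(OCc2ccccc2)cc(OC)c1OC
F3 | step 5 | 3-(benzyloxy)-2-iodo-5,6-dimethoxyphenyl N,N-diethylcarbamate | CCN(CC)C(=O)Oc1c(I)c(OCc2ccccc2)cc(OC)c1OC
F4 | step 12 | rac-5-(benzyloxy)-2-[5-(benzyloxy)-2-methoxyphenyl]-2,3-epoxy-7,8-dimethoxy-2,3-dihydro-4H-chromen-4-one (cis-fused flavone 2,3-oxide, racemic, one enantiomer drawn) | COc1ccc(OCc2ccccc2)cc1[C@]12O[C@H]1C(=O)c1c(OCc3ccccc3)cc(OC)c(OC)c1O2
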